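## Retrosynthetic overview

1. Target 13 ⇒ Mitsunobu inversion at C4 of the 2,4-cis alcohol 11 ⇒ hydride reduction of the (2S)-flavanone 10, the chemical counterpart of flavanone 4-reductase, in which C2 controls C4.
2. 10 ⇒ 5-O-prenylflavanone 7. The C8–prenyl bond is made after ring closure, as in the plant, by a Claisen–Cope prenyl walk O5→C6→C8.
3. 7 ⇒ chalcone 6. Ring C is the only ring built (rings A and B are bought). It is closed by a catalytic enantioselective oxa-Michael addition that copies chalcone isomerase and sets C2. The 6'-O-prenyl group leaves one free ortho-OH, so only one regioisomer can form.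
4. 6 ⇒ acetophenone 4 + 4-hydroxybenzaldehyde 5 (Claisen–Schmidt). 4 ⇒ phloracetophenone 1, Me2SO4 and prenyl bromide 2. No protecting groups are used.

Assumption: the SMILES is read as (2S,4R), that is 2,4-trans, with the 2-aryl group and the 4-OH on opposite faces of ring C.

## Route

**Step 1**
Reactants: 1 2',4',6'-trihydroxyacetophenone; 2 prenyl bromide
Product: 4 2'-hydroxy-4'-methoxy-6'-(3-methylbut-2-enyloxy)acetophenone, via 2',6'-dihydroxy-4'-methoxyacetophenone 3 (not isolated)
Conditions: Me2SO4 (1.0 equiv), K2CO3 (2.5 equiv), acetone, 25→40 °C, 5 h; then 2 (1.1 equiv), reflux, 8 h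
Reagents that add atoms: dimethyl sulfate, COS(=O)(=O)OC
Why: Two Williamson etherifications run in order of phenol reactivity: the unchelated, most acidic 4-OH is methylated first, one of the two equivalent ortho-OH groups of 3 is then prenylated, and the last OH is shut down by its hydrogen bond to the ketone and stays free for the ring closure (no stereocenter).

**Step 2**
Reactants: 4 2'-hydroxy-4'-methoxy-6'-(3-methylbut-2-enyloxy)acetophenone; 5 4-hydroxybenzaldehyde
Product: 6 (E)-2',4-dihydroxy-4'-methoxy-6'-(3-methylbut-2-enyloxy)chalcone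
Conditions: KOH (50% aq, 12 equiv), EtOH, 0→25 °C, 48 h, N2; cold 1 M HCl to pH 6
Reagents that add atoms: none
Why: Claisen–Schmidt aldol condensation (E1cB loss of water gives the E-enone), known to work unprotected for 2'-hydroxy-4',6'-dialkoxyacetophenones with 4-hydroxybenzaldehyde, because in strong base the product rests as the open bis-phenolate whose push-pull enone does not cyclise, so the chalcone and not racemic flavanone is isolated on cold neutralisation.

**Step 3**
Reactants: 6 (E)-2',4-dihydroxy-4'-methoxy-6'-(3-methylbut-2-enyloxy)chalcone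
Product: 7 (2S)-4'-hydroxy-7-methoxy-5-(3-methylbut-2-enyloxy)flavanone
Conditions: N-[3,5-bis(trifluoromethyl)phenyl]-N'-[(9R)-6'-methoxycinchonan-9-yl]thiourea (quinidine-derived, 15 mol %), PhCl, 0 °C, 72 h; short SiO2 plug to remove the catalyst; recrystallise (EtOAc–hexane) to raise ee
Reagents that add atoms: none
Why: Enantioselective intramolecular oxa-Michael addition (6-endo-trig) under bifunctional cinchona thiourea catalysis, a small-molecule copy of chalcone isomerase: the thiourea holds the ketone oxygen, the quinuclidine takes the proton of the only free ortho-OH, and the ion pair closes on one face of C-beta to set C2 as S (sense assigned by analogy with additions to chalcones by this catalyst family and checked by CD, the quinine-derived pseudoenantiomer giving the mirror image), while the 6'-alkoxy group twists the aryl ketone out of conjugation, which pulls the equilibrium to the flavanone.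

**Step 4**
Reactants: 7 (2S)-4'-hydroxy-7-methoxy-5-(3-methylbut-2-enyloxy)flavanone
Product: 10 (2S)-5,4'-dihydroxy-7-methoxy-8-(3-methylbut-2-enyl)flavanone, via ortho-dienone 8 (not isolated), via para-dienone 9 (not isolated)
Conditions: Eu(fod)3 (10 mol %), CHCl3 (ethanol-free), 75 °C, sealed tube, 20 h
Reagents that add atoms: none
Why: Lewis-acid-catalysed aromatic Claisen rearrangement followed by Cope rearrangement and tautomerisation (two [3,3] shifts, O5→C6 with allyl inversion, then C6→C8 with a second inversion that restores the normal prenyl group), known for 5-O-prenylflavanones; the oxophilic trivalent europium of Eu(fod)3, chelated between C4=O and O5, lets it run under neutral aprotic conditions in which C2 takes no part and is not epimerised, and C8 is reached because it is para to O5.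

**Step 5**
Reactants: 10 (2S)-5,4'-dihydroxy-7-methoxy-8-(3-methylbut-2-enyl)flavanone
Product: 11 (2S,4S)-2-(4-hydroxyphenyl)-7-methoxy-8-(3-methylbut-2-enyl)chroman-4,5-diol (2,4-cis)
Conditions: NaBH4 (2 equiv), THF–EtOH 4:1, −10→0 °C, 1 h; pH 7 phosphate buffer; Et3N-deactivated SiO2
Reagents that add atoms: none
Why: Substrate-controlled borohydride reduction: in the half-chair with the 2-aryl group equatorial, hydride adds axially on the face of axial H-2, the well-known course for flavanones, which gives the pseudo-equatorial 4-OH (2,4-cis, 4S), and the low temperature outruns base-induced ring opening so that C2 is kept.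

**Step 6**
Reactants: 11 (2S,4S)-2-(4-hydroxyphenyl)-7-methoxy-8-(3-methylbut-2-enyl)chroman-4,5-diol
Product: 13 (2S,4R)-2-(4-hydroxyphenyl)-7-methoxy-8-(3-methylbut-2-enyl)chroman-4,5-diol (target), via (2S,4R)-4-nitrobenzoate ester 12 (not isolated)
Conditions: 4-O2NC6H4CO2H (2.5 equiv), PPh3 (2.0 equiv), DIAD (2.0 equiv), THF–toluene, −20→0 °C, 2 h; then 1 M aq LiOH (8 equiv), 0 °C, 1 h; sat. aq NH4Cl; Et3N-deactivated SiO2
Reagents that add atoms: 4-nitrobenzoic acid, O=C(O)c1ccc(cc1)[N+](=O)[O-] (supplies the new C4 oxygen)
Why: Mitsunobu inversion then saponification: the far more acidic 4-nitrobenzoic acid outcompetes both phenols as nucleophile and enters C4 anti to the oxyphosphonium group, and because the ionised pathway (C4 cation or ortho-quinone methide of this electron-rich ring) is also captured axially, trans to the 2-aryl group and away from the peri 5-OH, both pathways give the 4R ester 12, whose acyl–oxygen cleavage by cold aqueous LiOH (which also removes any phenol esters) keeps the C4–O bond and gives the 2,4-trans alcohol, which cannot re-ionise in base.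

## Compound list

1 | 2',4',6'-trihydroxyacetophenone (phloracetophenone) | CC(=O)c1c(O)cc(O)cc1O | starting material
2 | prenyl bromide (1-bromo-3-methylbut-2-ene) | CC(C)=CCBr | starting material
3 | 2',6'-dihydroxy-4'-methoxyacetophenone (not isolated) | COc1cc(O)c(C(C)=O)c(O)c1 | intermediate
4 | 2'-hydroxy-4'-methoxy-6'-(3-methylbut-2-enyloxy)acetophenone | COc1cc(O)c(C(C)=O)c(OCC=C(C)C)c1 | intermediate
5 | 4-hydroxybenzaldehyde | O=Cc1ccc(O)cc1 | starting material
6 | (E)-2',4-dihydroxy-4'-methoxy-6'-(3-methylbut-2-enyloxy)chalcone | COc1cc(O)c(C(=O)/C=C/c2ccc(O)cc2)c(OCC=C(C)C)c1 | intermediate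
7 | (2S)-4'-hydroxy-7-methoxy-5-(3-methylbut-2-enyloxy)flavanone | COc1cc(OCC=C(C)C)c2c(c1)O[C@H](c1ccc(O)cc1)CC2=O | intermediate
8 | ortho-dienone: (2S)-2-(4-hydroxyphenyl)-7-methoxy-6-(2-methylbut-3-en-2-yl)-2,3-dihydrochromene-4,5(6H)-dione, both C6 epimers (not isolated) | COC1=CC2=C(C(=O)C1C(C)(C)C=C)C(=O)C[C@@H](c1ccc(O)cc1)O2 | intermediate
9 | para-dienone: (2S)-2-(4-hydroxyphenyl)-7-methoxy-8-(3-methylbut-2-enyl)-2,3-dihydrochromene-4,5(8H)-dione, both C8 epimers (not isolated) | COC1=CC(=O)C2=C(C1CC=C(C)C)O[C@H](c1ccc(O)cc1)CC2=O | intermediate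
10 | (2S)-5,4'-dihydroxy-7-methoxy-8-(3-methylbut-2-enyl)flavanone | COc1cc(O)c2c(c1CC=C(C)C)O[C@H](c1ccc(O)cc1)CC2=O | intermediate
11 | (2S,4S)-2-(4-hydroxyphenyl)-7-methoxy-8-(3-methylbut-2-enyl)chroman-4,5-diol (2,4-cis) | COc1cc(O)c2c(c1CC=C(C)C)O[C@H](c1ccc(O)cc1)C[C@@H]2O | intermediate
12 | (2S,4R)-5-hydroxy-2-(4-hydroxyphenyl)-7-methoxy-8-(3-methylbut-2-enyl)chroman-4-yl 4-nitrobenzoate (not isolated) | COc1cc(O)c2c(c1CC=C(C)C)O[C@H](c1ccc(O)cc1)C[C@H]2OC(=O)c1ccc(cc1)[N+](=O)[O-] | intermediate
13 | (2S,4R)-4,5,4'-trihydroxy-7-methoxy-8-prenylflavan (2,4-trans) | COc1cc(O)c2c(c1CC=C(C)C)O[C@H](c1ccc(O)cc1)C[C@H]2O | target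

## Step count and risks

Total step count: 6. Longest linear sequence: 6 (1→4→6→7→10→11→13).

**Most likely to fail, first: step 3.**
- The donor 4-OH slows the cyclisation. It can also be deprotonated in place of the 2'-OH.
- The reaction is reversible, so the ee may be only moderate.

The fallback sets out from chalcone 6 and comes back at flavanone 7.
- Chalcone 6 is stirred with DBU/HCO2H and RuCl[(S,S)-TsDPEN](p-cymene) (1 mol %) in MeCN at 30 °C.
- The base closes and re-opens ring C without stereocontrol. Compound 7 and its mirror image, (2R)-4'-hydroxy-7-methoxy-5-(3-methylbut-2-enyloxy)flavanone F1, therefore interconvert through 6.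
- The catalyst reduces only the 2S ketone (dynamic kinetic resolution by asymmetric transfer hydrogenation). This gives (2S,4S)-2-(4-hydroxyphenyl)-7-methoxy-5-(3-methylbut-2-enyloxy)chroman-4-ol F2.
- MnO2 in CH2Cl2 at room temperature then re-oxidises the benzylic alcohol to 7 of high ee.
- The fallback costs one extra step.

**Second: step 6.**
- The unprotected, very easily ionised triol may oligomerise through its quinone methide under Mitsunobu activation.

The fallback sets out from 11 and comes back at 13. It replaces activation and displacement by solvolytic epimerisation, the reaction type by which 3,4-trans leucoanthocyanidins are converted into their 3,4-cis epimers.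
- Compound 11 is held at high dilution (0.005 M) in THF and pH 4 acetate buffer at 30 °C.
- It loses water to the (2S)-2-(4-hydroxyphenyl)-7-methoxy-8-(3-methylbut-2-enyl)-2,3-dihydrochromen-5-one ortho-quinone methide F7 (or its protonated form, the C4 cation).
- Water re-adds preferentially along the axial trajectory, trans to the 2-aryl group.
- The cis/trans mixture is separated on Et3N-deactivated silica, and recovered 11 is recycled.

**Third: step 4.**
- The ortho-dienone 8 can tautomerise to the 6-(1,1-dimethylallyl) isomer before the Cope shift.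
- Prolonged heating with a Lewis acid may erode the ee at C2.

The fallback sets out from 4 and comes back at 10. It moves the two sigmatropic shifts ahead of ring closure, where no stereocenter exists.
- Compound 4 is heated in N,N-diethylaniline at 190 °C to give 2',6'-dihydroxy-4'-methoxy-3'-(3-methylbut-2-enyl)acetophenone F3.
- MOMCl/iPr2NEt in CH2Cl2 caps the less hindered OH, the one not flanked by the prenyl group. This gives 2'-hydroxy-4'-methoxy-6'-(methoxymethoxy)-3'-(3-methylbut-2-enyl)acetophenone F4.
- Condensation with 5 under the conditions of step 2 gives (E)-2',4-dihydroxy-4'-methoxy-6'-(methoxymethoxy)-3'-(3-methylbut-2-enyl)chalcone F5.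
- The catalyst of step 3 closes the only free ortho-OH onto the enone. This gives (2S)-4'-hydroxy-7-methoxy-5-(methoxymethoxy)-8-(3-methylbut-2-enyl)flavanone F6.
- Catalytic HCl in MeOH at 40 °C removes the peri acetal to give 10. The 8-prenyl group has no free ortho-OH with which to cyclise.
- The fallback costs two extra steps.

## Further compounds

F1 | step 3 | (2R)-4'-hydroxy-7-methoxy-5-(3-methylbut-2-enyloxy)flavanone | COc1cc(OCC=C(C)C)c2c(c1)O[C@@H](c1ccc(O)cc1)CC2=O
F2 | step 3 | (2S,4S)-2-(4-hydroxyphenyl)-7-methoxy-5-(3-methylbut-2-enyloxy)chroman-4-ol | COc1cc(OCC=C(C)C)c2c(c1)O[C@H](c1ccc(O)cc1)C[C@@H]2O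
F3 | step 4 | 2',6'-dihydroxy-4'-methoxy-3'-(3-methylbut-2-enyl)acetophenone | COc1cc(O)c(C(C)=O)c(O)c1CC=C(C)C
F4 | step 4 | 2'-hydroxy-4'-methoxy-6'-(methoxymethoxy)-3'-(3-methylbut-2-enyl)acetophenone | COCOc1cc(OC)c(CC=C(C)C)c(O)c1C(C)=O
F5 | step 4 | (E)-2',4-dihydroxy-4'-methoxy-6'-(methoxymethoxy)-3'-(3-methylbut-2-enyl)chalcone | COCOc1cc(OC)c(CC=C(C)C)c(O)c1C(=O)/C=C/c1ccc(O)cc1
F6 | step 4 | (2S)-4'-hydroxy-7-methoxy-5-(methoxymethoxy)-8-(3-methylbut-2-enyl)flavanone | COCOc1cc(OC)c(CC=C(C)C)c2O[C@H](c3ccc(O)cc3)CC(=O)c12
F7 | step 6 | (2S)-2-(4-hydroxyphenyl)-7-methoxy-8-(3-methylbut-2-enyl)-2,3-dihydrochromen-5-one ortho-quinone methide | COC1=CC(=O)C2=CC[C@@H](c3ccc(O)cc3)OC2=C1CC=C(C)C
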